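**Retrosynthetic overview**
1. Target ⇒ global desilylation, then C13=C14 by Julia–Kocienski olefination: C17 trienyl BT-sulfone (cis-diol ring, 32) + C20 aldehyde (lactone + oxabicycle, 20).
2. Aldehyde 20 ⇒ Stille coupling of the (E)-vinylstannane of the oxabicycle (13) with a 3-bromo-5-ylidenebutenolide (18); the butenolide ring ⇒ tandem Sonogashira/5-exo-dig lactonisation of (E)-2,3-dibromoacrylic acid with (E)-3-methylpent-2-en-4-yn-1-ol.
3. 7-Oxabicyclo[2.2.1]heptane ⇒ transannular opening of an anti-5′,6′-epoxide by the 3′-OH; epoxide ⇒ Sharpless epoxidation of a cyclohexenylmethanol.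
4. cis-Diol ring ⇒ allylic oxidation and cis-selective reduction of the same cyclohexenecarboxylate 6; chain by two HWE homologations (C5, then C2).
5. Ester 6 (source of both carbocycles) ⇒ ketoisophorone via ene-reductase, then ketoreductase, enol triflate and carbonylation. Ring order: both carbocycles are carried from ketoisophorone; oxirane (step 7) → oxanorbornane (step 11); butenolide (step 14) is made separately.

Assumption: reagents are not numbered (only skeleton-contributing starting materials, intermediates and the target are); carotenoid-style locants are used in the Why lines (diol ring C1–C6, chain C7–C18 ending at the lactone ylidene carbon, oxabicycle C1′–C6′); TBS = tert-butyldimethylsilyl, BT = 1,3-benzothiazol-2-yl.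

The tartrate enantiomer in step 7 and the face selectivity in step 18 were assigned by working through the selectivity models by hand; nothing in this route has been run.

**Route**

Step 1
Reactants: 1 ketoisophorone (2,6,6-trimethylcyclohex-2-ene-1,4-dione)
Product: 2 (6R)-levodione [(R)-2,2,6-trimethylcyclohexane-1,4-dione]
Conditions: ene-reductase (Old Yellow Enzyme type), NADP+ (cat.), glucose dehydrogenase, D-glucose, phosphate buffer pH 6.5, 30 °C
Reagents that add atoms: none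
Why: Ene-reductase asymmetric conjugate reduction (flavin hydride to C3, active-site proton to C2, net trans addition) in which the enzyme pocket fixes the methyl-bearing centre as 6R, the first stereocentre of the route.

Step 2
Reactants: 2 (6R)-levodione
Product: 3 (4R,6R)-actinol [(4R,6R)-4-hydroxy-2,2,6-trimethylcyclohexan-1-one]
Conditions: ketoreductase (levodione-reductase type), NAD+ (cat.), glucose dehydrogenase, D-glucose, phosphate buffer pH 7, 30 °C; recrystallise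
Reagents that add atoms: none
Why: Ketoreductase reduction of the unhindered C4 carbonyl with enzyme-controlled hydride delivery gives the 4R carbinol (trans to the 6-methyl) and leaves the hindered C1 ketone untouched.

Step 3
Reactants: 3 (4R,6R)-actinol
Product: 4 (4R,6R)-4-(TBSO)-2,2,6-trimethylcyclohexan-1-one
Conditions: TBSCl, imidazole, DMF, rt
Reagents that add atoms: tert-butyldimethylsilyl chloride CC(C)(C)[Si](C)(C)Cl
Why: Standard silylation of the secondary alcohol; no stereocentre is touched.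

Step 4
Reactants: 4 (4R,6R)-4-(TBSO)-2,2,6-trimethylcyclohexan-1-one
Product: 5 (R)-4-(TBSO)-2,6,6-trimethylcyclohex-1-en-1-yl trifluoromethanesulfonate
Conditions: KHMDS, THF, −78 °C; then PhNTf2, −78 → 0 °C
Reagents that add atoms: N-phenylbis(trifluoromethanesulfonimide) O=S(=O)(N(c1ccccc1)S(=O)(=O)C(F)(F)F)C(F)(F)F
Why: Enolate O-triflation at the only enolisable position (C6–H); this planarises the relay centre C6 on purpose, while the silyloxy carbinol centre is untouched.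

Step 5
Reactants: 5 (R)-4-(TBSO)-2,6,6-trimethylcyclohex-1-en-1-yl triflate
Product: 6 methyl (R)-4-(TBSO)-2,6,6-trimethylcyclohex-1-ene-1-carboxylate
Conditions: Pd(OAc)2 (5 mol%), PPh3, CO (1 atm), MeOH, Et3N, DMF, 60 °C
Reagents that add atoms: carbon monoxide [C-]#[O+]; methanol CO
Why: Pd-catalysed methoxycarbonylation of the vinyl triflate (oxidative addition, CO insertion, methanolysis) gives the enoate from which both end groups are made.

Step 6
Reactants: 6 methyl (R)-4-(TBSO)-2,6,6-trimethylcyclohex-1-ene-1-carboxylate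
Product: 7 [(R)-4-(TBSO)-2,6,6-trimethylcyclohex-1-en-1-yl]methanol
Conditions: DIBAL-H, CH2Cl2, −78 °C; Rochelle salt
Reagents that add atoms: none
Why: DIBAL reduction of the conjugated ester to the allylic alcohol needed for a directed epoxidation.

Step 7
Reactants: 7 [(R)-4-(TBSO)-2,6,6-trimethylcyclohex-1-en-1-yl]methanol
Product: 8 [(1R,4S,6R)-4-(TBSO)-2,2,6-trimethyl-7-oxabicyclo[4.1.0]heptan-1-yl]methanol (epoxide anti to OTBS)
Conditions: Ti(OiPr)4 (20 mol%), D-(−)-diethyl tartrate, TBHP, 4 Å MS, CH2Cl2, −20 °C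
Reagents that add atoms: tert-butyl hydroperoxide CC(C)(C)OO
Why: Sharpless asymmetric epoxidation under reagent control; D-(−)-DET delivers oxygen to the alkene face anti to the C3′ silyloxy group, setting C5′ (R) and C6′ (R).

Step 8
Reactants: 8 anti-epoxy alcohol
Product: 9 (1S,4S,6R)-4-(TBSO)-2,2,6-trimethyl-7-oxabicyclo[4.1.0]heptane-1-carbaldehyde
Conditions: TPAP (5 mol%), NMO, 4 Å MS, CH2Cl2, rt
Reagents that add atoms: none
Why: Ley–Griffith oxidation is neutral, so the epoxide and silyl ether survive and the α-quaternary aldehyde cannot epimerise.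

Step 9
Reactants: 9 epoxy aldehyde
Product: 10 (1R,4S,6R)-4-(TBSO)-1-ethynyl-2,2,6-trimethyl-7-oxabicyclo[4.1.0]heptane
Conditions: dimethyl (1-diazo-2-oxopropyl)phosphonate, K2CO3, MeOH, 0 °C → rt
Reagents that add atoms: Ohira–Bestmann reagent COP(=O)(OC)C(=[N+]=[N-])C(C)=O
Why: Seyferth–Gilbert homologation (Ohira–Bestmann variant) turns the non-enolisable aldehyde into the terminal alkyne without touching the epoxide stereocentres.

Step 10
Reactants: 10 silyl-protected epoxy alkyne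
Product: 11 (1R,3S,6R)-6-ethynyl-1,5,5-trimethyl-7-oxabicyclo[4.1.0]heptan-3-ol
Conditions: TBAF, THF, 0 °C → rt
Reagents that add atoms: none
Why: Fluoride desilylation frees the 3′-OH that lies anti to the epoxide.

Step 11
Reactants: 11 anti-epoxy alkynol
Product: 12 (1S,2R,4S)-1-ethynyl-2,6,6-trimethyl-7-oxabicyclo[2.2.1]heptan-2-ol
Conditions: CSA (10 mol%), CH2Cl2, 0 °C
Reagents that add atoms: none
Why: Acid-catalysed transannular epoxide opening (the cyclisation used for 1,4-cineole-type ethers): the anti 3′-OH attacks the propargylic C6′ from the backside with inversion, C5′ keeps its C–O bond as the endo tertiary alcohol, and an alkynyl group cannot undergo the furanoid rearrangement.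

Step 12
Reactants: 12 oxabicyclic alkynol
Product: 13 (1R,2R,4S)-2,6,6-trimethyl-1-[(E)-2-(tributylstannyl)ethenyl]-7-oxabicyclo[2.2.1]heptan-2-ol
Conditions: Bu3SnH, PdCl2(PPh3)2 (2 mol%), THF, 0 °C → rt
Reagents that add atoms: tributyltin hydride CCCC[SnH](CCCC)CCCC
Why: Pd-catalysed syn-hydrostannation; the fully substituted propargylic carbon sends tin to the terminal carbon, giving the (E)-β-stannane.

Step 13
Reactants: 14 propiolic acid
Product: 15 (E)-2,3-dibromoacrylic acid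
Conditions: Br2, CHCl3, rt, dark; recrystallise
Reagents that add atoms: bromine BrBr
Why: Anti addition of bromine to the alkyne gives the E-dibromide, in which the C3 bromide is cis to the carboxyl group as the lactonisation requires.

Step 14
Reactants: 15 (E)-2,3-dibromoacrylic acid; 16 (E)-3-methylpent-2-en-4-yn-1-ol
Product: 18 (Z)-3-bromo-5-[(E)-4-hydroxy-2-methylbut-2-en-1-ylidene]furan-2(5H)-one, via bromo-enynoic acid 17 (not isolated)
Conditions: PdCl2(PPh3)2 (5 mol%), CuI (10 mol%), Et3N, MeCN, rt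
Reagents that add atoms: none
Why: Tandem Sonogashira coupling at the more reactive β C–Br, then metal-mediated 5-exo-dig anti-oxymetalation/protonation of the cis carboxylate onto the alkyne, which gives the Z-ylidene butenolide and keeps the α-bromide.

Step 15
Reactants: 13 (E)-vinylstannane; 18 3-bromo-ylidenebutenolide
Product: 19 (Z)-5-[(E)-4-hydroxy-2-methylbut-2-en-1-ylidene]-3-{(E)-2-[(1R,2R,4S)-2-hydroxy-2,6,6-trimethyl-7-oxabicyclo[2.2.1]heptan-1-yl]ethenyl}furan-2(5H)-one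
Conditions: Pd2(dba)3 (2.5 mol%), AsPh3 (20 mol%), NMP, rt → 40 °C
Reagents that add atoms: none
Why: Stille coupling of the α-bromo butenolide with the vinylstannane proceeds with retention of both alkene geometries and tolerates the free hydroxyls.

Step 16
Reactants: 19 dienyl alcohol
Product: 20 (E)-4-[(Z)-4-{(E)-2-[(1R,2R,4S)-2-hydroxy-2,6,6-trimethyl-7-oxabicyclo[2.2.1]heptan-1-yl]ethenyl}-5-oxofuran-2(5H)-ylidene]-3-methylbut-2-enal
Conditions: MnO2, CH2Cl2, rt
Reagents that add atoms: none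
Why: MnO2 oxidises only the primary allylic alcohol; the tertiary alcohol and the lactone are inert.

Step 17
Reactants: 6 methyl (R)-4-(TBSO)-2,6,6-trimethylcyclohex-1-ene-1-carboxylate
Product: 21 methyl (S)-4-(TBSO)-2,6,6-trimethyl-3-oxocyclohex-1-ene-1-carboxylate
Conditions: Rh2(cap)4 (1 mol%), TBHP (70% aq), K2CO3 (cat.), CH2Cl2, rt
Reagents that add atoms: tert-butyl hydroperoxide CC(C)(C)OO
Why: Dirhodium-caprolactamate/TBHP allylic oxidation (tert-butylperoxyl radical H-abstraction) at the only ring allylic CH2 (C4) gives the γ-keto enoate; the silyloxy centre is unchanged.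

Step 18
Reactants: 21 keto ester
Product: 22 methyl (3R,4S)-3-hydroxy-4-(TBSO)-2,6,6-trimethylcyclohex-1-ene-1-carboxylate
Conditions: L-Selectride, THF, −78 °C; then H2O
Reagents that add atoms: none
Why: Bulky-hydride 1,2-reduction (the β-carbon is fully substituted): hydride enters anti to the adjacent non-chelating OTBS (steric approach/Felkin control), which sets C4 as R, cis to the C3 oxygen.

Step 19
Reactants: 22 cis-hydroxy silyl ether
Product: 23 methyl (3R,4S)-3,4-bis(TBSO)-2,6,6-trimethylcyclohex-1-ene-1-carboxylate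
Conditions: TBSOTf, 2,6-lutidine, CH2Cl2, −78 → 0 °C
Reagents that add atoms: tert-butyldimethylsilyl triflate CC(C)(C)[Si](C)(C)OS(=O)(=O)C(F)(F)F
Why: Silyl triflate protects the hindered allylic alcohol; with both oxygens as TBS ethers, any earlier 1,2-silyl migration is of no consequence.

Step 20
Reactants: 23 bis-TBS ester
Product: 24 [(3R,4S)-3,4-bis(TBSO)-2,6,6-trimethylcyclohex-1-en-1-yl]methanol
Conditions: DIBAL-H, CH2Cl2, −78 → 0 °C; Rochelle salt
Reagents that add atoms: none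
Why: DIBAL reduction of the hindered conjugated ester to the primary allylic alcohol.

Step 21
Reactants: 24 allylic alcohol
Product: 25 (3R,4S)-3,4-bis(TBSO)-2,6,6-trimethylcyclohex-1-ene-1-carbaldehyde
Conditions: TPAP (5 mol%), NMO, 4 Å MS, CH2Cl2, rt
Reagents that add atoms: none
Why: Ley–Griffith oxidation gives the cyclocitral-type enal under neutral conditions.

Step 22
Reactants: 25 enal
Product: 26 ethyl (2E,4E)-5-[(3R,4S)-3,4-bis(TBSO)-2,6,6-trimethylcyclohex-1-en-1-yl]-3-methylpenta-2,4-dienoate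
Conditions: triethyl (E)-3-methyl-4-phosphonocrotonate, LiHMDS, THF/DMPU, −78 → 0 °C; chromatography to remove the minor 2Z isomer
Reagents that add atoms: ethyl (E)-4-(diethoxyphosphoryl)-3-methylbut-2-enoate CCOC(=O)/C=C(\C)CP(=O)(OCC)OCC
Why: Horner–Wadsworth–Emmons olefination of the hindered aldehyde forms C7=C8 as E, and the C9=C10 geometry is carried over from the (E)-phosphonate.

Step 23
Reactants: 26 dienoate
Product: 27 (2E,4E)-5-[(3R,4S)-3,4-bis(TBSO)-2,6,6-trimethylcyclohex-1-en-1-yl]-3-methylpenta-2,4-dien-1-ol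
Conditions: DIBAL-H, CH2Cl2, −78 °C; Rochelle salt
Reagents that add atoms: none
Why: 1,2-Reduction of the dienoate without alkene isomerisation.

Step 24
Reactants: 27 dienol
Product: 28 (2E,4E)-5-[(3R,4S)-3,4-bis(TBSO)-2,6,6-trimethylcyclohex-1-en-1-yl]-3-methylpenta-2,4-dienal
Conditions: MnO2, CH2Cl2, rt
Reagents that add atoms: none
Why: Selective MnO2 oxidation of the primary allylic alcohol.

Step 25
Reactants: 28 dienal
Product: 29 ethyl (2E,4E,6E)-7-[(3R,4S)-3,4-bis(TBSO)-2,6,6-trimethylcyclohex-1-en-1-yl]-5-methylhepta-2,4,6-trienoate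
Conditions: triethyl phosphonoacetate, NaH, THF, 0 °C → rt
Reagents that add atoms: triethyl phosphonoacetate CCOC(=O)CP(=O)(OCC)OCC
Why: Horner–Wadsworth–Emmons olefination of an unhindered enal gives the disubstituted C11=C12 bond E-selectively.

Step 26
Reactants: 29 trienoate
Product: 30 (2E,4E,6E)-7-[(3R,4S)-3,4-bis(TBSO)-2,6,6-trimethylcyclohex-1-en-1-yl]-5-methylhepta-2,4,6-trien-1-ol
Conditions: DIBAL-H, CH2Cl2, −78 °C; Rochelle salt
Reagents that add atoms: none
Why: DIBAL reduction of the ester to the trienyl alcohol.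

Step 27
Reactants: 30 trienol
Product: 31 2-({(2E,4E,6E)-7-[(3R,4S)-3,4-bis(TBSO)-2,6,6-trimethylcyclohex-1-en-1-yl]-5-methylhepta-2,4,6-trien-1-yl}sulfanyl)-1,3-benzothiazole
Conditions: 2-mercaptobenzothiazole, PPh3, DIAD, THF, 0 °C
Reagents that add atoms: 2-mercaptobenzothiazole Sc1nc2ccccc2s1
Why: Mitsunobu thioetherification of the primary allylic alcohol by direct SN2 displacement.

Step 28
Reactants: 31 BT sulfide
Product: 32 2-({(2E,4E,6E)-7-[(3R,4S)-3,4-bis(TBSO)-2,6,6-trimethylcyclohex-1-en-1-yl]-5-methylhepta-2,4,6-trien-1-yl}sulfonyl)-1,3-benzothiazole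
Conditions: (NH4)6Mo7O24·4H2O (10 mol%), 30% H2O2, EtOH, 0 °C → rt
Reagents that add atoms: hydrogen peroxide OO
Why: Molybdate-catalysed peroxide oxidation converts sulfide to sulfone chemoselectively and does not epoxidise the conjugated triene.

Step 29
Reactants: 32 trienyl BT sulfone; 20 butenolide aldehyde
Product: 34 3,4-bis-O-TBS ether of the target (all-E chain and Z-ylidene lactone), via 13Z-isomer 33 (not isolated)
Conditions: NaHMDS (2.2 equiv), THF, −78 °C → rt, dark; then crude in benzene, rt, fluorescent room light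
Reagents that add atoms: none
Why: Julia–Kocienski olefination (addition, Smiles rearrangement, loss of SO2 and benzothiazolone) forms C13=C14; the cis portion relaxes to the all-trans polyene on equilibration, and the tertiary alcohol is less acidic than the sulfone so it is tolerated.

Step 30
Reactants: 34 bis-TBS ether of the target
Product: 35 target CNP0216838.1
Conditions: HF·pyridine, pyridine, THF, 0 °C → rt
Reagents that add atoms: none
Why: Buffered fluoride desilylation removes both secondary TBS groups without ionising the allylic C4 alcohol or opening the ylidene lactone; no stereocentre is affected.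

**Compound list**
1 | ketoisophorone | CC1=CC(=O)CC(C)(C)C1=O | starting material
2 | (6R)-levodione | C[C@@H]1CC(=O)CC(C)(C)C1=O | intermediate
3 | (4R,6R)-actinol | C[C@@H]1C[C@@H](O)CC(C)(C)C1=O | intermediate
4 | (4R,6R)-4-(TBSO)-2,2,6-trimethylcyclohexan-1-one | C[C@@H]1C[C@@H](O[Si](C)(C)C(C)(C)C)CC(C)(C)C1=O | intermediate
5 | (R)-4-(TBSO)-2,6,6-trimethylcyclohex-1-en-1-yl triflate | CC1=C(OS(=O)(=O)C(F)(F)F)C(C)(C)C[C@H](O[Si](C)(C)C(C)(C)C)C1 | intermediate
6 | methyl (R)-4-(TBSO)-2,6,6-trimethylcyclohex-1-ene-1-carboxylate | CC1=C(C(=O)OC)C(C)(C)C[C@H](O[Si](C)(C)C(C)(C)C)C1 | intermediate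
7 | [(R)-4-(TBSO)-2,6,6-trimethylcyclohex-1-en-1-yl]methanol | CC1=C(CO)C(C)(C)C[C@H](O[Si](C)(C)C(C)(C)C)C1 | intermediate
8 | [(1R,4S,6R)-4-(TBSO)-2,2,6-trimethyl-7-oxabicyclo[4.1.0]heptan-1-yl]methanol | C[C@]12O[C@@]1(CO)C(C)(C)C[C@H](O[Si](C)(C)C(C)(C)C)C2 | intermediate
9 | (1S,4S,6R)-4-(TBSO)-2,2,6-trimethyl-7-oxabicyclo[4.1.0]heptane-1-carbaldehyde | C[C@]12O[C@@]1(C=O)C(C)(C)C[C@H](O[Si](C)(C)C(C)(C)C)C2 | intermediate
10 | (1R,4S,6R)-4-(TBSO)-1-ethynyl-2,2,6-trimethyl-7-oxabicyclo[4.1.0]heptane | C[C@]12O[C@@]1(C#C)C(C)(C)C[C@H](O[Si](C)(C)C(C)(C)C)C2 | intermediate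
11 | (1R,3S,6R)-6-ethynyl-1,5,5-trimethyl-7-oxabicyclo[4.1.0]heptan-3-ol | C[C@]12O[C@@]1(C#C)C(C)(C)C[C@H](O)C2 | intermediate
12 | (1S,2R,4S)-1-ethynyl-2,6,6-trimethyl-7-oxabicyclo[2.2.1]heptan-2-ol | C#C[C@@]12O[C@@H](CC1(C)C)C[C@@]2(C)O | intermediate
13 | (1R,2R,4S)-2,6,6-trimethyl-1-[(E)-2-(tributylstannyl)ethenyl]-7-oxabicyclo[2.2.1]heptan-2-ol | CCCC[Sn](CCCC)(CCCC)/C=C/[C@@]12O[C@@H](CC1(C)C)C[C@@]2(C)O | intermediate
14 | propiolic acid | C#CC(=O)O | starting material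
15 | (E)-2,3-dibromoacrylic acid | Br/C=C(/Br)C(=O)O | intermediate
16 | (E)-3-methylpent-2-en-4-yn-1-ol | C#C/C(C)=C/CO | starting material
17 | (2E,6E)-2-bromo-8-hydroxy-6-methylocta-2,6-dien-4-ynoic acid | OC/C=C(C)/C#C/C=C(/Br)C(=O)O | intermediate (not isolated)
18 | (Z)-3-bromo-5-[(E)-4-hydroxy-2-methylbut-2-en-1-ylidene]furan-2(5H)-one | OC/C=C(C)/C=C1C=C(Br)C(=O)O/1 | intermediate
19 | (Z)-5-[(E)-4-hydroxy-2-methylbut-2-en-1-ylidene]-3-{(E)-2-[(1R,2R,4S)-2-hydroxy-2,6,6-trimethyl-7-oxabicyclo[2.2.1]heptan-1-yl]ethenyl}furan-2(5H)-one | OC/C=C(C)/C=C1C=C(/C=C/[C@@]23O[C@@H](CC2(C)C)C[C@@]3(C)O)C(=O)O/1 | intermediate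
20 | (E)-4-[(Z)-4-{(E)-2-[(1R,2R,4S)-2-hydroxy-2,6,6-trimethyl-7-oxabicyclo[2.2.1]heptan-1-yl]ethenyl}-5-oxofuran-2(5H)-ylidene]-3-methylbut-2-enal | O=C/C=C(C)/C=C1C=C(/C=C/[C@@]23O[C@@H](CC2(C)C)C[C@@]3(C)O)C(=O)O/1 | intermediate
21 | methyl (S)-4-(TBSO)-2,6,6-trimethyl-3-oxocyclohex-1-ene-1-carboxylate | CC1=C(C(=O)OC)C(C)(C)C[C@H](O[Si](C)(C)C(C)(C)C)C1=O | intermediate
22 | methyl (3R,4S)-3-hydroxy-4-(TBSO)-2,6,6-trimethylcyclohex-1-ene-1-carboxylate | CC1=C(C(=O)OC)C(C)(C)C[C@H](O[Si](C)(C)C(C)(C)C)[C@@H]1O | intermediate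
23 | methyl (3R,4S)-3,4-bis(TBSO)-2,6,6-trimethylcyclohex-1-ene-1-carboxylate | CC1=C(C(=O)OC)C(C)(C)C[C@H](O[Si](C)(C)C(C)(C)C)[C@@H]1O[Si](C)(C)C(C)(C)C | intermediate
24 | [(3R,4S)-3,4-bis(TBSO)-2,6,6-trimethylcyclohex-1-en-1-yl]methanol | CC1=C(CO)C(C)(C)C[C@H](O[Si](C)(C)C(C)(C)C)[C@@H]1O[Si](C)(C)C(C)(C)C | intermediate
25 | (3R,4S)-3,4-bis(TBSO)-2,6,6-trimethylcyclohex-1-ene-1-carbaldehyde | CC1=C(C=O)C(C)(C)C[C@H](O[Si](C)(C)C(C)(C)C)[C@@H]1O[Si](C)(C)C(C)(C)C | intermediate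
26 | ethyl (2E,4E)-5-[(3R,4S)-3,4-bis(TBSO)-2,6,6-trimethylcyclohex-1-en-1-yl]-3-methylpenta-2,4-dienoate | CC1=C(/C=C/C(C)=C/C(=O)OCC)C(C)(C)C[C@H](O[Si](C)(C)C(C)(C)C)[C@@H]1O[Si](C)(C)C(C)(C)C | intermediate
27 | (2E,4E)-5-[(3R,4S)-3,4-bis(TBSO)-2,6,6-trimethylcyclohex-1-en-1-yl]-3-methylpenta-2,4-dien-1-ol | CC1=C(/C=C/C(C)=C/CO)C(C)(C)C[C@H](O[Si](C)(C)C(C)(C)C)[C@@H]1O[Si](C)(C)C(C)(C)C | intermediate
28 | (2E,4E)-5-[(3R,4S)-3,4-bis(TBSO)-2,6,6-trimethylcyclohex-1-en-1-yl]-3-methylpenta-2,4-dienal | CC1=C(/C=C/C(C)=C/C=O)C(C)(C)C[C@H](O[Si](C)(C)C(C)(C)C)[C@@H]1O[Si](C)(C)C(C)(C)C | intermediate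
29 | ethyl (2E,4E,6E)-7-[(3R,4S)-3,4-bis(TBSO)-2,6,6-trimethylcyclohex-1-en-1-yl]-5-methylhepta-2,4,6-trienoate | CC1=C(/C=C/C(C)=C/C=C/C(=O)OCC)C(C)(C)C[C@H](O[Si](C)(C)C(C)(C)C)[C@@H]1O[Si](C)(C)C(C)(C)C | intermediate
30 | (2E,4E,6E)-7-[(3R,4S)-3,4-bis(TBSO)-2,6,6-trimethylcyclohex-1-en-1-yl]-5-methylhepta-2,4,6-trien-1-ol | CC1=C(/C=C/C(C)=C/C=C/CO)C(C)(C)C[C@H](O[Si](C)(C)C(C)(C)C)[C@@H]1O[Si](C)(C)C(C)(C)C | intermediate
31 | 2-({(2E,4E,6E)-7-[(3R,4S)-3,4-bis(TBSO)-2,6,6-trimethylcyclohex-1-en-1-yl]-5-methylhepta-2,4,6-trien-1-yl}sulfanyl)-1,3-benzothiazole | CC1=C(/C=C/C(C)=C/C=C/CSc2nc3ccccc3s2)C(C)(C)C[C@H](O[Si](C)(C)C(C)(C)C)[C@@H]1O[Si](C)(C)C(C)(C)C | intermediate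
32 | 2-({(2E,4E,6E)-7-[(3R,4S)-3,4-bis(TBSO)-2,6,6-trimethylcyclohex-1-en-1-yl]-5-methylhepta-2,4,6-trien-1-yl}sulfonyl)-1,3-benzothiazole | CC1=C(/C=C/C(C)=C/C=C/CS(=O)(=O)c2nc3ccccc3s2)C(C)(C)C[C@H](O[Si](C)(C)C(C)(C)C)[C@@H]1O[Si](C)(C)C(C)(C)C | intermediate
33 | 3,4-bis-O-TBS ether of the target with a cis (Z) C13=C14 bond | CC1=C(/C=C/C(C)=C/C=C/C=C\C=C(C)\C=C2C=C(/C=C/[C@@]34O[C@@H](CC3(C)C)C[C@@]4(C)O)C(=O)O\2)C(C)(C)C[C@H](O[Si](C)(C)C(C)(C)C)[C@@H]1O[Si](C)(C)C(C)(C)C | intermediate (not isolated)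
34 | 3,4-bis-O-TBS ether of the target (all-E chain, Z-ylidene lactone) | CC1=C(/C=C/C(C)=C/C=C/C=C/C=C(C)/C=C2C=C(/C=C/[C@@]34O[C@@H](CC3(C)C)C[C@@]4(C)O)C(=O)O/2)C(C)(C)C[C@H](O[Si](C)(C)C(C)(C)C)[C@@H]1O[Si](C)(C)C(C)(C)C | intermediate
35 | CNP0216838.1: (Z)-5-[(2E,4E,6E,8E,10E)-11-[(3R,4S)-3,4-dihydroxy-2,6,6-trimethylcyclohex-1-en-1-yl]-2,9-dimethylundeca-2,4,6,8,10-pentaen-1-ylidene]-3-{(E)-2-[(1R,2R,4S)-2-hydroxy-2,6,6-trimethyl-7-oxabicyclo[2.2.1]heptan-1-yl]ethenyl}furan-2(5H)-one | CC1=C(/C=C/C(C)=C/C=C/C=C/C=C(C)/C=C2C=C(/C=C/[C@@]34O[C@@H](CC3(C)C)C[C@@]4(C)O)C(=O)O/2)C(C)(C)C[C@H](O)[C@@H]1O | target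

**Totals and risks**
Total steps: 30. Longest linear sequence: 19 steps (1–5, then 17–30).

Most likely to fail:

Step 11 (transannular epoxide opening). The C5′–O bond may ionise instead, giving ring-contraction or Meinwald products. The fallback sets out from 11 and comes back at 12. Complex the alkyne with Co2(CO)8 (CH2Cl2, rt) to give the epoxy-alkynol dicobalt hexacarbonyl complex F1. BF3·OEt2 at −78 °C then ionises the epoxide only at the cobalt-stabilised propargylic carbon (Nicholas cation), which the 3′-OH can capture only across the ring from its own face, giving the oxabicyclic alkynol dicobalt hexacarbonyl complex F2. Oxidative decomplexation with ceric ammonium nitrate (acetone, 0 °C) returns 12.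

Step 17 (allylic oxidation next to the silyloxy carbon of an electron-poor alkene). Conversion may be low. The fallback sets out from 6 and comes back at 21. Wohl–Ziegler bromination (NBS, AIBN, PhCF3, 80 °C) at the ring allylic CH2 gives methyl (4S)-3-bromo-4-(TBSO)-2,6,6-trimethylcyclohex-1-ene-1-carboxylate F3 as a C3 epimer mixture. Amine-oxide oxidation of the bromide (N-methylmorpholine N-oxide, MeCN, rt; displacement then elimination, Kornblum/Ganem type) gives enone 21; the C3 configuration of F3 does not matter.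

Step 18 (facial selectivity, or competing conjugate reduction of the keto-enoate). The fallback sets out from 21 and comes back at 22. Luche reduction (NaBH4, CeCl3·7H2O, MeOH, −78 °C) is strictly 1,2 and is expected to give mainly the trans alcohol, methyl (3S,4S)-3-hydroxy-4-(TBSO)-2,6,6-trimethylcyclohex-1-ene-1-carboxylate F4. Mitsunobu inversion (4-nitrobenzoic acid, PPh3, DIAD, THF) gives methyl (3R,4S)-4-(TBSO)-2,6,6-trimethyl-3-[(4-nitrobenzoyl)oxy]cyclohex-1-ene-1-carboxylate F5. Methanolysis (K2CO3, MeOH, 0 °C) gives 22.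

**Further compounds**
F1 | step 11 | hexacarbonyldicobalt (μ-alkyne) complex of (1R,3S,6R)-6-ethynyl-1,5,5-trimethyl-7-oxabicyclo[4.1.0]heptan-3-ol | C[C@]12O[C@@]1(C#C)C(C)(C)C[C@H](O)C2.[C-]#[O+].[C-]#[O+].[C-]#[O+].[C-]#[O+].[C-]#[O+].[C-]#[O+].[Co].[Co]
F2 | step 11 | hexacarbonyldicobalt (μ-alkyne) complex of (1S,2R,4S)-1-ethynyl-2,6,6-trimethyl-7-oxabicyclo[2.2.1]heptan-2-ol | C#C[C@@]12O[C@@H](CC1(C)C)C[C@@]2(C)O.[C-]#[O+].[C-]#[O+].[C-]#[O+].[C-]#[O+].[C-]#[O+].[C-]#[O+].[Co].[Co]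
F3 | step 17 | methyl (4S)-3-bromo-4-(TBSO)-2,6,6-trimethylcyclohex-1-ene-1-carboxylate (C3 epimer mixture) | CC1=C(C(=O)OC)C(C)(C)C[C@H](O[Si](C)(C)C(C)(C)C)C1Br
F4 | step 18 | methyl (3S,4S)-3-hydroxy-4-(TBSO)-2,6,6-trimethylcyclohex-1-ene-1-carboxylate | CC1=C(C(=O)OC)C(C)(C)C[C@H](O[Si](C)(C)C(C)(C)C)[C@H]1O
F5 | step 18 | methyl (3R,4S)-4-(TBSO)-2,6,6-trimethyl-3-[(4-nitrobenzoyl)oxy]cyclohex-1-ene-1-carboxylate | CC1=C(C(=O)OC)C(C)(C)C[C@H](O[Si](C)(C)C(C)(C)C)[C@@H]1OC(=O)c2ccc(cc2)[N+](=O)[O-]
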